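**Retrosynthetic overview**
1. Target 2 ⇒ disconnect the C3–Br bond (electrophilic aromatic substitution) ⇒ 5,7-dibromo-1H-indole 1 plus a Br⁺ source (NBS).
2. No ring is formed: the indole bicycle and the 5- and 7-bromines are bought in 1.
3. C3 is the most nucleophilic carbon of 1 and the benzo ring is deactivated by its two bromines, so the C3–Br bond is the only new bond.

Assumption: the target is achiral (planar aromatic, no stereocentre), so "single enantiomer" has no bearing; 5,7-dibromo-1H-indole (CAS 36132-08-8) is taken as a catalogue starting material.

**Step 1**
Reactants: 1 5,7-dibromo-1H-indole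
Product: 2 3,5,7-tribromo-1H-indole (target)
Conditions: NBS (1.05 equiv, added in portions), dry DMF, 0 °C → rt, 1–2 h, dark
Reagents that add atoms: N-bromosuccinimide (NBS), O=C1CCC(=O)N1Br
Why: Electrophilic aromatic substitution (NBS bromination of an indole) occurs at the enamine-like C3, because the benzo ring is deactivated and C5/C7 are already substituted, so one equivalent of Br⁺ gives the 3-bromo product; no stereocentre is formed.

**Compound list**
1 | 5,7-dibromo-1H-indole | Brc1cc(Br)c2[nH]ccc2c1 | starting material
2 | 3,5,7-tribromo-1H-indole | Brc1cc(Br)c2[nH]cc(Br)c2c1 | target

**Total step count:** 1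
**Longest linear sequence:** 1 step

**Steps most likely to fail**
The route has only one step, so only one step can be named.

Step 1 (C3 bromination of the free NH indole). The risks are over-bromination at C2, oxidation to oxindole-type products if the DMF is wet, and decomposition of the free 3-bromoindole on silica, in acid or in light. The fallback sets out from 1 and comes back to the route at 2. It changes the approach from direct halogenation to protect, brominate, deprotect. Treat 1 with Boc2O and catalytic DMAP in MeCN at rt to give tert-butyl 5,7-dibromo-1H-indole-1-carboxylate F1. Brominate this less electron-rich carbamate at C3 with NBS in MeCN (or Br2 in CH2Cl2 if sluggish) to give tert-butyl 3,5,7-tribromo-1H-indole-1-carboxylate F2, which tolerates chromatography and storage. Finally remove the N-Boc group by mild methanolysis (catalytic K2CO3, MeOH/THF, rt to 50 °C) to give 2, which then needs only an extractive work-up and crystallisation.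

**Further compounds**
F1 | step 1 | tert-butyl 5,7-dibromo-1H-indole-1-carboxylate | CC(C)(C)OC(=O)n1ccc2cc(Br)cc(Br)c21
F2 | step 1 | tert-butyl 3,5,7-tribromo-1H-indole-1-carboxylate | CC(C)(C)OC(=O)n1cc(Br)c2cc(Br)cc(Br)c21
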